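## Retrosynthetic overview

1. The last C–C bond made is the CH2 bridge to C8 of ring A. The ortho-quinone methide of the acylphloroglucinol (from its Mannich base) is captured by 5,7,3',4'-tetra-O-benzylcatechin at C8, and global hydrogenolysis then gives the target.
2. C2 and C3 (2R,3S, trans) are set together by reagent-controlled syn hydroboration–oxidation of the C2=C3 enol ether of a flav-2-ene.
3. Ring C is closed in one domino step from a ring A 2-bromobenzyl chloride and the ring B aryl methyl ketone. C3–C4 forms by enolate C-benzylation and O1–C8a by copper-catalysed enolate O-arylation.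
4. Enabling feature: O1–C2–C3 of ring C is the O–C–C of the enolate of the ring B acetophenone (C2 is the carbonyl carbon, C3 the methyl carbon). C4–C4a–C8a of ring A is a benzylic carbon beside an aryl carbon that is meta to O5 and O7, the pattern of a 5-bromoresorcinol diether, so ring A enters as a 1,3-bis-electrophile with bromine marking C8a.
5. Order of rings: rings A, B and the acylphloroglucinol ring are bought as arenes; ring C is the only ring formed (step 4).

Key step: step 4

Remark: the dibenzyl ether of 5-bromoresorcinol, 3,4-bis(benzyloxy)acetophenone and C-methylphloracetophenone are taken as commercially available. Flavan numbering (O1, C2, C3, C4, C4a, C5–C8, C8a; rings A, B, C) is used throughout.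

## Route

Step 1
Reactants: 1 1,3-bis(benzyloxy)-5-bromobenzene
Product: 2 2,4-bis(benzyloxy)-6-bromobenzaldehyde
Conditions: POCl3, DMF, 0 → 70 °C; then H2O
Reagents that add atoms: N,N-dimethylformamide, CN(C)C=O; water, O
Why: Vilsmeier–Haack formylation should attack the carbon that is para to one benzyloxy group, ortho to the other and next to bromine, because the carbon between the two ether groups is the more hindered of the activated positions.

Step 2
Reactants: 2 2,4-bis(benzyloxy)-6-bromobenzaldehyde
Product: 3 [2,4-bis(benzyloxy)-6-bromophenyl]methanol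
Conditions: NaBH4, THF/MeOH, 0 °C
Reagents that add atoms: none
Why: Borohydride reduction of the aryl aldehyde gives the benzylic alcohol and leaves the aryl bromide and the benzyl ethers untouched.

Step 3
Reactants: 3 [2,4-bis(benzyloxy)-6-bromophenyl]methanol
Product: 4 1,5-bis(benzyloxy)-3-bromo-2-(chloromethyl)benzene
Conditions: SOCl2, CH2Cl2, 0 °C; used crude
Reagents that add atoms: thionyl chloride, O=S(Cl)Cl
Why: Chlorodehydroxylation through the chlorosulfite is fast for this electron-rich benzylic alcohol, and the labile chloride is carried on without purification.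

Step 4
Reactants: 4 1,5-bis(benzyloxy)-3-bromo-2-(chloromethyl)benzene; 5 1-[3,4-bis(benzyloxy)phenyl]ethan-1-one
Product: 7 5,7-bis(benzyloxy)-2-[3,4-bis(benzyloxy)phenyl]-4H-chromene, via C-benzylated ketone 6 (not isolated)
Conditions: 5 (1.5 equiv), KOt-Bu (2.5 equiv), CuI (10 mol %), 1,10-phenanthroline (20 mol %), 1,4-dioxane, 20 → 100 °C
Reagents that add atoms: none
Why: Proposed new method: the potassium enolate of 5 is C-benzylated by 4 in an SN2 step (C3–C4), and the enolate of the resulting ketone 6, whose favoured Z geometry holds O1 and C4 cis, then undergoes Ullmann-type O-arylation catalysed by monovalent copper (oxidative addition into C8a–Br, then C–O reductive elimination from a seven-membered aryl–copper enolate chelate) to form O1–C8a. The closest known reaction type is the copper-catalysed domino C-benzylation/O-arylation of 1,3-dicarbonyl compounds with 2-bromobenzyl bromides to 4H-chromenes, together with the copper-catalysed intramolecular O-arylation of simple ketone enolates to benzofurans; the new element is a non-activated aryl methyl ketone, hence the stronger base. Ring C closes in a six-membered mode by attack of the enolate oxygen on the aryl carbon with the C–Br bond exocyclic (formally 6-exo), and the product keeps the C2=C3 enol ether conjugated with ring B. No stereocentre is created; C2 and C3 are left as the prochiral alkene that step 5 needs. The selectivities required are C- over O-benzylation (soft benzylic chloride, potassium enolate in an ether solvent), mono- over dialkylation (5 in excess, and the monoalkylated enolate is drained irreversibly by ring closure) and O- over C-arylation (C-arylation at C3 would close a benzocyclobutene), while the regiochemistry on ring A is fixed because bromine sits only on C8a.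

Step 5
Reactants: 7 5,7-bis(benzyloxy)-2-[3,4-bis(benzyloxy)phenyl]-4H-chromene
Product: 9 (2R,3S)-5,7-bis(benzyloxy)-2-[3,4-bis(benzyloxy)phenyl]chroman-3-ol, via flavan-3-yl(isopinocampheyl)borane 8 (not isolated)
Conditions: IpcBH2 (prepared from (+)-α-pinene), THF, −25 °C; then NaOH, H2O2, H2O, 0 → 20 °C
Reagents that add atoms: hydrogen peroxide, OO
Why: In this asymmetric hydroboration–oxidation boron adds to C3 (the β-carbon of the enol ether) and hydrogen to C2 on the same face, so the C3 oxygen introduced with retention ends trans to the C2 aryl group, and the face is chosen by the isopinocampheyl group, which by analogy with 1-arylcycloalkenes should give the (2R,3S) isomer.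

Step 6
Reactants: 10 1-(2,4,6-trihydroxy-3-methylphenyl)ethan-1-one
Product: 11 1-[4,6-bis(benzyloxy)-2-hydroxy-3-methylphenyl]ethan-1-one
Conditions: BnBr (2.1 equiv), K2CO3, acetone, reflux
Reagents that add atoms: benzyl bromide, BrCc1ccccc1
Why: Williamson etherification should occur first at the para hydroxyl and then at the less hindered ortho hydroxyl, leaving free the carbonyl-chelated hydroxyl that is flanked by the methyl group.

Step 7
Reactants: 11 1-[4,6-bis(benzyloxy)-2-hydroxy-3-methylphenyl]ethan-1-one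
Product: 12 1-[4,6-bis(benzyloxy)-2-methoxy-3-methylphenyl]ethan-1-one
Conditions: MeI, K2CO3, DMF, 50 °C
Reagents that add atoms: iodomethane, CI
Why: Williamson O-methylation of the remaining chelated phenol under forcing carbonate conditions installs the single methyl ether of the target.

Step 8
Reactants: 12 1-[4,6-bis(benzyloxy)-2-methoxy-3-methylphenyl]ethan-1-one
Product: 13 1-(4,6-dihydroxy-2-methoxy-3-methylphenyl)ethan-1-one
Conditions: H2 (1 atm), Pd/C, EtOAc/MeOH, 20 °C
Reagents that add atoms: none
Why: Hydrogenolysis of the two benzyl ethers frees the phenols needed for aminomethylation, and the aryl ketone should not be reduced under these mild conditions.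

Step 9
Reactants: 13 1-(4,6-dihydroxy-2-methoxy-3-methylphenyl)ethan-1-one
Product: 14 1-{3-[(dimethylamino)methyl]-2,4-dihydroxy-6-methoxy-5-methylphenyl}ethan-1-one
Conditions: aq. CH2O, aq. Me2NH, EtOH, 0 → 20 °C
Reagents that add atoms: formaldehyde, C=O; dimethylamine, CNC
Why: The Mannich reaction can only occur at the single unsubstituted ring carbon, which lies between the two phenols, and gives a bench-stable precursor of the ortho-quinone methide.

Step 10
Reactants: 9 (2R,3S)-5,7-bis(benzyloxy)-2-[3,4-bis(benzyloxy)phenyl]chroman-3-ol; 14 1-{3-[(dimethylamino)methyl]-2,4-dihydroxy-6-methoxy-5-methylphenyl}ethan-1-one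
Product: 16 1-{3-[[(2R,3S)-5,7-bis(benzyloxy)-2-[3,4-bis(benzyloxy)phenyl]-3-hydroxychroman-8-yl]methyl]-2,4-dihydroxy-6-methoxy-5-methylphenyl}ethan-1-one, via ortho-quinone methide 15 (not isolated)
Conditions: 14 (1.3 equiv), AcOH (3 equiv), (CF3)2CHOH/CH2Cl2, 40 °C
Reagents that add atoms: none
Why: Loss of dimethylamine from the protonated Mannich base gives the ortho-quinone methide 15, which should alkylate ring A of 9 in a Friedel–Crafts-type conjugate addition at C8, the more nucleophilic and less hindered of the two free positions, without touching C2 or C3.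

Step 11
Reactants: 16 1-{3-[[(2R,3S)-5,7-bis(benzyloxy)-2-[3,4-bis(benzyloxy)phenyl]-3-hydroxychroman-8-yl]methyl]-2,4-dihydroxy-6-methoxy-5-methylphenyl}ethan-1-one
Product: 17 pilosanol N, 1-{3-[[(2R,3S)-2-(3,4-dihydroxyphenyl)-3,5,7-trihydroxychroman-8-yl]methyl]-2,4-dihydroxy-6-methoxy-5-methylphenyl}ethan-1-one
Conditions: H2 (1 atm), Pd(OH)2/C, THF/MeOH, 20 °C
Reagents that add atoms: none
Why: Hydrogenolysis of the four benzyl ethers should release the target, since the diarylmethane bridge, ring C and the hydrogen-bonded acetyl group are stable to these conditions.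

## Compound list

1 | 1,3-bis(benzyloxy)-5-bromobenzene | Brc1cc(OCc2ccccc2)cc(OCc2ccccc2)c1 | starting material
2 | 2,4-bis(benzyloxy)-6-bromobenzaldehyde | O=Cc1c(Br)cc(OCc2ccccc2)cc1OCc1ccccc1 | intermediate
3 | [2,4-bis(benzyloxy)-6-bromophenyl]methanol | OCc1c(Br)cc(OCc2ccccc2)cc1OCc1ccccc1 | intermediate
4 | 1,5-bis(benzyloxy)-3-bromo-2-(chloromethyl)benzene | ClCc1c(Br)cc(OCc2ccccc2)cc1OCc1ccccc1 | intermediate
5 | 1-[3,4-bis(benzyloxy)phenyl]ethan-1-one | CC(=O)c1ccc(OCc2ccccc2)c(OCc2ccccc2)c1 | starting material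
6 | 3-[2,4-bis(benzyloxy)-6-bromophenyl]-1-[3,4-bis(benzyloxy)phenyl]propan-1-one (not isolated) | O=C(CCc1c(Br)cc(OCc2ccccc2)cc1OCc1ccccc1)c1ccc(OCc2ccccc2)c(OCc2ccccc2)c1 | intermediate
7 | 5,7-bis(benzyloxy)-2-[3,4-bis(benzyloxy)phenyl]-4H-chromene | C1(c2ccc(OCc3ccccc3)c(OCc3ccccc3)c2)=CCc2c(OCc3ccccc3)cc(OCc3ccccc3)cc2O1 | intermediate
8 | [trans-5,7-bis(benzyloxy)-2-[3,4-bis(benzyloxy)phenyl]chroman-3-yl](isopinocampheyl)borane, boron on C3 in the spatial position that the hydroxyl of 9 takes (not isolated) | C[C@H]1[C@H](B[C@H]3Cc4c(OCc5ccccc5)cc(OCc5ccccc5)cc4O[C@@H]3c3ccc(OCc4ccccc4)c(OCc4ccccc4)c3)C[C@@H]2C[C@H]1C2(C)C | intermediate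
9 | (2R,3S)-5,7-bis(benzyloxy)-2-[3,4-bis(benzyloxy)phenyl]chroman-3-ol (5,7,3',4'-tetra-O-benzyl-(+)-catechin) | O[C@H]1Cc2c(OCc3ccccc3)cc(OCc3ccccc3)cc2O[C@@H]1c1ccc(OCc2ccccc2)c(OCc2ccccc2)c1 | intermediate
10 | 1-(2,4,6-trihydroxy-3-methylphenyl)ethan-1-one | CC(=O)c1c(O)cc(O)c(C)c1O | starting material
11 | 1-[4,6-bis(benzyloxy)-2-hydroxy-3-methylphenyl]ethan-1-one | CC(=O)c1c(O)c(C)c(OCc2ccccc2)cc1OCc1ccccc1 | intermediate
12 | 1-[4,6-bis(benzyloxy)-2-methoxy-3-methylphenyl]ethan-1-one | COc1c(C)c(OCc2ccccc2)cc(OCc2ccccc2)c1C(C)=O | intermediate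
13 | 1-(4,6-dihydroxy-2-methoxy-3-methylphenyl)ethan-1-one | COc1c(C)c(O)cc(O)c1C(C)=O | intermediate
14 | 1-{3-[(dimethylamino)methyl]-2,4-dihydroxy-6-methoxy-5-methylphenyl}ethan-1-one | COc1c(C)c(O)c(CN(C)C)c(O)c1C(C)=O | intermediate
15 | 4-acetyl-5-hydroxy-3-methoxy-2-methyl-6-methylidenecyclohexa-2,4-dien-1-one (ortho-quinone methide, not isolated) | CC(=O)C1=C(O)C(=C)C(=O)C(C)=C1OC | intermediate
16 | 1-{3-[[(2R,3S)-5,7-bis(benzyloxy)-2-[3,4-bis(benzyloxy)phenyl]-3-hydroxychroman-8-yl]methyl]-2,4-dihydroxy-6-methoxy-5-methylphenyl}ethan-1-one | COc1c(C)c(O)c(Cc2c(OCc3ccccc3)cc(OCc3ccccc3)c3c2O[C@H](c2ccc(OCc4ccccc4)c(OCc4ccccc4)c2)[C@@H](O)C3)c(O)c1C(C)=O | intermediate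
17 | pilosanol N | COc1c(C)c(O)c(Cc2c(O)cc(O)c3c2O[C@H](c2ccc(O)c(O)c2)[C@@H](O)C3)c(O)c1C(C)=O | target

## Step count and risks

Total step count: 11. Longest linear sequence: 7 steps (steps 1, 2, 3, 4, 5, 10, 11).

**Step 4.** What may go wrong: dialkylation of 5, O-benzylation, base-induced drift of the C2=C3 double bond into conjugation with ring A, or stalling of the copper-mediated C–O ring closure in the strongly basic one-pot medium. Fallback: the two bonds are made in separate steps of known type. Setting out from 2 and 5, Claisen–Schmidt condensation (KOH, EtOH/THF, 20 °C) should give (E)-3-[2,4-bis(benzyloxy)-6-bromophenyl]-1-[3,4-bis(benzyloxy)phenyl]prop-2-en-1-one F1. Conjugate reduction of the enone with [(Ph3P)CuH]6 (cat.) and polymethylhydrosiloxane in toluene, which spares the aryl bromide and the benzyl ethers, gives ketone 6 as an isolated compound. Ring closure by enolate O-arylation under the weaker-base conditions used for benzofurans (CuI, N,N-dimethylglycine, K3PO4, DMF, 110 °C) returns to the route at 7.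

**Step 5.** What may go wrong: insufficient discrimination of the two alkene faces by the isopinocampheyl group on an enol ether flanked by two arenes, or β-elimination of the β-alkoxyborane with opening of ring C before oxidation. Fallback: a racemic hydroboration followed by classical resolution. Setting out from 7, BH3·SMe2 (THF, 0 °C) and NaOH/H2O2 should give racemic trans-5,7-bis(benzyloxy)-2-[3,4-bis(benzyloxy)phenyl]chroman-3-ol F2. Esterification with (S)-2-methoxy-2-phenylacetic acid (DCC, DMAP, CH2Cl2) gives (2R,3S)-5,7-bis(benzyloxy)-2-[3,4-bis(benzyloxy)phenyl]chroman-3-yl (S)-2-methoxy-2-phenylacetate F3 and (2S,3R)-5,7-bis(benzyloxy)-2-[3,4-bis(benzyloxy)phenyl]chroman-3-yl (S)-2-methoxy-2-phenylacetate F4, which are separated by chromatography or crystallisation. Saponification of the (2R,3S) ester (LiOH, THF/MeOH/H2O) returns to the route at 9.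

**Step 10.** What may go wrong: attack of the quinone methide at C6, double alkylation at C6 and C8, or reversible O-alkylation that consumes the electrophile. Fallback: the polarity is reversed and C8 is marked first. Setting out from 9, bromination with N-bromosuccinimide (CH2Cl2, −78 → 0 °C), expected at C8, gives (2R,3S)-5,7-bis(benzyloxy)-2-[3,4-bis(benzyloxy)phenyl]-8-bromochroman-3-ol F5. Deprotonation of the hydroxyl with MeLi, bromine–lithium exchange with t-BuLi (THF, −78 °C) and quenching with DMF give (2R,3S)-5,7-bis(benzyloxy)-2-[3,4-bis(benzyloxy)phenyl]-3-hydroxychromane-8-carbaldehyde F6. NaBH4 reduction gives (2R,3S)-5,7-bis(benzyloxy)-2-[3,4-bis(benzyloxy)phenyl]-8-(hydroxymethyl)chroman-3-ol F7. Acid-catalysed Friedel–Crafts benzylation of 13 at its only free ring carbon with this alcohol (TsOH cat., CH2Cl2, 0 °C) returns to the route at 16.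

Further compounds
F1 | step 4 | (E)-3-[2,4-bis(benzyloxy)-6-bromophenyl]-1-[3,4-bis(benzyloxy)phenyl]prop-2-en-1-one | O=C(/C=C/c1c(Br)cc(OCc2ccccc2)cc1OCc1ccccc1)c1ccc(OCc2ccccc2)c(OCc2ccccc2)c1
F2 | step 5 | racemic trans-5,7-bis(benzyloxy)-2-[3,4-bis(benzyloxy)phenyl]chroman-3-ol (2R,3S and 2S,3R) | O[C@H]1Cc2c(OCc3ccccc3)cc(OCc3ccccc3)cc2O[C@@H]1c1ccc(OCc2ccccc2)c(OCc2ccccc2)c1.O[C@@H]1Cc2c(OCc3ccccc3)cc(OCc3ccccc3)cc2O[C@H]1c1ccc(OCc2ccccc2)c(OCc2ccccc2)c1
F3 | step 5 | (2R,3S)-5,7-bis(benzyloxy)-2-[3,4-bis(benzyloxy)phenyl]chroman-3-yl (S)-2-methoxy-2-phenylacetate | CO[C@H](C(=O)O[C@H]1Cc2c(OCc3ccccc3)cc(OCc3ccccc3)cc2O[C@@H]1c1ccc(OCc2ccccc2)c(OCc2ccccc2)c1)c1ccccc1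
F4 | step 5 | (2S,3R)-5,7-bis(benzyloxy)-2-[3,4-bis(benzyloxy)phenyl]chroman-3-yl (S)-2-methoxy-2-phenylacetate | CO[C@H](C(=O)O[C@@H]1Cc2c(OCc3ccccc3)cc(OCc3ccccc3)cc2O[C@H]1c1ccc(OCc2ccccc2)c(OCc2ccccc2)c1)c1ccccc1
F5 | step 10 | (2R,3S)-5,7-bis(benzyloxy)-2-[3,4-bis(benzyloxy)phenyl]-8-bromochroman-3-ol | O[C@H]1Cc2c(OCc3ccccc3)cc(OCc3ccccc3)c(Br)c2O[C@@H]1c1ccc(OCc2ccccc2)c(OCc2ccccc2)c1
F6 | step 10 | (2R,3S)-5,7-bis(benzyloxy)-2-[3,4-bis(benzyloxy)phenyl]-3-hydroxychromane-8-carbaldehyde | O=Cc1c(OCc2ccccc2)cc(OCc2ccccc2)c2c1O[C@H](c1ccc(OCc3ccccc3)c(OCc3ccccc3)c1)[C@@H](O)C2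
F7 | step 10 | (2R,3S)-5,7-bis(benzyloxy)-2-[3,4-bis(benzyloxy)phenyl]-8-(hydroxymethyl)chroman-3-ol | OCc1c(OCc2ccccc2)cc(OCc2ccccc2)c2c1O[C@H](c1ccc(OCc3ccccc3)c(OCc3ccccc3)c1)[C@@H](O)C2
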